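**Retrosynthetic overview**
1. The acrylic acid unit is traced back to a carboxyl carbon at C2: C(=CH2)CO2H ⇐ enol triflate + CO/H2O ⇐ methyl ketone ⇐ carboxylic acid + MeLi.
2. The only ring, the 3,6-dihydro-2H-pyran, is closed late at C4=C5 by metathesis of an acyclic α-(2-alkylallyloxy) ketone.
3. Key disconnection C2–C3: an Ireland–Claisen [3,3] rearrangement of an allylic glycolate. Its chair transition state passes the bought carbinol configuration of (S)-1-(benzyloxy)but-3-en-2-ol, made from benzyl (S)-glycidyl ether, on to C2.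
4. The glycolate ether comes from bromoacetic acid and 2-(homofarnesyl)allyl alcohol, which is made from methallyl alcohol dianion and (2E,6E)-farnesyl bromide.

Assumption: (2E,6E)-farnesyl bromide and benzyl (S)-glycidyl ether (≥98 % ee) are bought isomerically pure; the target stereocentre reads as 2R.

**Step 1**
Reactants: 1 2-methylprop-2-en-1-ol (methallyl alcohol); 2 (2E,6E)-farnesyl bromide
Product: 4 (5E,9E)-6,10,14-trimethyl-2-methylidenepentadeca-5,9,13-trien-1-ol, via dilithiated methallyl alcohol 3 (not isolated)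
Conditions: 1, n-BuLi (2.2 equiv), TMEDA, Et2O, 0 °C → rt; then 2, THF, −78 °C → rt; H2O
Reagents that add atoms: n-butyllithium, [Li]CCCC (its lithium stays only in 3)
Why: SN2 alkylation of the allylic C,O-dianion at carbon by the primary allylic bromide installs the whole side chain with both E-alkenes untouched, and no stereocentre is formed.

**Step 2**
Reactants: 4; 5 bromoacetic acid
Product: 6 2-{[(5E,9E)-6,10,14-trimethyl-2-methylidenepentadeca-5,9,13-trien-1-yl]oxy}acetic acid
Conditions: NaH (3 equiv), THF, 0 °C → reflux; then 1 M HCl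
Reagents that add atoms: none
Why: Williamson ether synthesis of the sodium alkoxide with sodium bromoacetate forms the future O1–C6 ether and the glycolate carbon that becomes C2.

**Step 3**
Reactants: 7 benzyl (S)-glycidyl ether
Product: 9 (2S)-1-(benzyloxy)but-3-en-2-ol, via sulfonium alkoxide betaine 8 (not isolated)
Conditions: Me3S+ I− (3 equiv), n-BuLi (2.9 equiv), THF, −10 °C → rt; H2O
Reagents that add atoms: trimethylsulfonium iodide, C[S+](C)C.[I-]
Why: In this one-carbon epoxide-to-allylic-alcohol homologation, dimethylsulfonium methylide opens the epoxide at its CH2 end and a second ylide eliminates Me2S; the C–O bond of the bought stereocentre is never touched, so it is retained.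

**Step 4**
Reactants: 6; 9
Product: 10 (2S)-1-(benzyloxy)but-3-en-2-yl 2-{[(5E,9E)-6,10,14-trimethyl-2-methylidenepentadeca-5,9,13-trien-1-yl]oxy}acetate
Conditions: DCC, DMAP (cat.), CH2Cl2, 0 °C → rt
Reagents that add atoms: none
Why: Steglich esterification acylates the carbinol oxygen without touching its C–O bond, so the (S)-centre is carried unchanged into the allylic glycolate.

**Step 5 (key step)**
Reactants: 10
Product: 14 (2R,4E)-6-(benzyloxy)-2-{[(5E,9E)-6,10,14-trimethyl-2-methylidenepentadeca-5,9,13-trien-1-yl]oxy}hex-4-enoic acid, via chelated lithium enolate 11 (not isolated), via (Z)-silyl ketene acetal 12 (not isolated), via trimethylsilyl ester 13 (not isolated)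
Conditions: TMSCl/Et3N, then LiHMDS (1.3 equiv), THF, −78 °C → rt; then dilute aq. HCl/THF
Reagents that add atoms: lithium hexamethyldisilazide, [Li]N([Si](C)(C)C)[Si](C)(C)C (lithium only in 11); chlorotrimethylsilane, C[Si](C)(C)Cl (silicon only in 12 and 13)
Why: In this Ireland–Claisen [3,3]-sigmatropic rearrangement the chelation-controlled (Z)-silyl ketene acetal reacts through a chair with CH2OBn equatorial, so the C2–C3 bond forms suprafacially and the bought (S)-carbinol centre is traded for the (2R)-centre and a 4E-alkene.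

**Step 6**
Reactants: 14
Product: 16 (3R,5E)-7-(benzyloxy)-3-{[(5E,9E)-6,10,14-trimethyl-2-methylidenepentadeca-5,9,13-trien-1-yl]oxy}hept-5-en-2-one, via dilithium gem-diolate 15 (not isolated)
Conditions: MeLi (2.3 equiv), Et2O, −78 → 0 °C; inverse quench into cold 1 M HCl
Reagents that add atoms: methyllithium, [Li]C
Why: Methyllithium adds to the lithium carboxylate and stops at the stable gem-diolate, which collapses to the methyl ketone only on quenching, so there is no over-addition and no enolisable ketone is exposed to base (C2 retained).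

**Step 7**
Reactants: 16
Product: 17 1-{(2R)-5-[(3E,7E)-4,8,12-trimethyltrideca-3,7,11-trien-1-yl]-3,6-dihydro-2H-pyran-2-yl}ethan-1-one
Conditions: Grubbs II (5 mol %), CH2Cl2 (2 mM), 40 °C
Reagents that add atoms: none
Why: In this ring-closing metathesis the carbene loads at the 1,2-disubstituted alkene and closes onto the 1,1-disubstituted alkene, giving the six-membered ring with the trisubstituted C4=C5 bond; the hindered chain alkenes do not compete and C2 is untouched.

**Step 8**
Reactants: 17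
Product: 19 1-{(2R)-5-[(3E,7E)-4,8,12-trimethyltrideca-3,7,11-trien-1-yl]-3,6-dihydro-2H-pyran-2-yl}ethenyl trifluoromethanesulfonate, via potassium enolate 18 (not isolated)
Conditions: 17 added to KHMDS (1.15 equiv), THF, −78 °C; PhNTf2, −78 → −20 °C; cold dilute HCl wash
Reagents that add atoms: potassium hexamethyldisilazide, [K]N([Si](C)(C)C)[Si](C)(C)C (potassium only in 18); N-phenylbis(trifluoromethanesulfonimide), O=S(=O)(N(c1ccccc1)S(=O)(=O)C(F)(F)F)C(F)(F)F
Why: Kinetic enolisation with a bulky base in excess removes a CH3 proton rather than the hindered C2–H, and O-triflation fixes the terminal enol triflate, so C2 is not epimerised.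

**Step 9**
Reactants: 19
Product: 20 2-{(2R)-5-[(3E,7E)-4,8,12-trimethyltrideca-3,7,11-trien-1-yl]-3,6-dihydro-2H-pyran-2-yl}prop-2-enoic acid (target)
Conditions: Pd(OAc)2 (5 mol %), dppf (6 mol %), Et3N (3 equiv), CO (1 atm), DMF/H2O 9:1, 50 °C; acidic work-up (pH 3)
Reagents that add atoms: carbon monoxide, [C-]#[O+]; water, O
Why: In this palladium-catalysed hydroxycarbonylation, oxidative addition into the vinyl triflate, CO insertion and hydrolysis of the acyl-palladium give the α-substituted acrylic acid directly under mild conditions that leave the polyene, the allylic ether and C2 intact.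

**Compound list**
1 | 2-methylprop-2-en-1-ol | C=C(C)CO | starting material
2 | (2E,6E)-farnesyl bromide | BrC/C=C(\C)CC/C=C(\C)CCC=C(C)C | starting material
3 | dilithiated methallyl alcohol | [Li]CC(=C)CO[Li] | intermediate (not isolated)
4 | (5E,9E)-6,10,14-trimethyl-2-methylidenepentadeca-5,9,13-trien-1-ol | OCC(=C)CC/C=C(\C)CC/C=C(\C)CCC=C(C)C | intermediate
5 | bromoacetic acid | OC(=O)CBr | starting material
6 | 2-{[(5E,9E)-6,10,14-trimethyl-2-methylidenepentadeca-5,9,13-trien-1-yl]oxy}acetic acid | OC(=O)COCC(=C)CC/C=C(\C)CC/C=C(\C)CCC=C(C)C | intermediate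
7 | benzyl (S)-glycidyl ether | C1O[C@@H]1COCc1ccccc1 | starting material
8 | [(3S)-4-(benzyloxy)-3-oxidobutyl]dimethylsulfonium (betaine) | C[S+](C)CC[C@H]([O-])COCc1ccccc1 | intermediate (not isolated)
9 | (2S)-1-(benzyloxy)but-3-en-2-ol | C=C[C@H](O)COCc1ccccc1 | intermediate
10 | (2S)-1-(benzyloxy)but-3-en-2-yl ester of 6 | C=C[C@H](OC(=O)COCC(=C)CC/C=C(\C)CC/C=C(\C)CCC=C(C)C)COCc1ccccc1 | intermediate
11 | chelated lithium enolate of 10 (ether oxygen cis to OLi) | [Li]O/C(O[C@@H](C=C)COCc1ccccc1)=C\OCC(=C)CC/C=C(\C)CC/C=C(\C)CCC=C(C)C | intermediate (not isolated)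
12 | (Z)-trimethylsilyl ketene acetal of 10 | C[Si](C)(C)O/C(O[C@@H](C=C)COCc1ccccc1)=C\OCC(=C)CC/C=C(\C)CC/C=C(\C)CCC=C(C)C | intermediate (not isolated)
13 | trimethylsilyl ester of 14 (2R,4E) | C[Si](C)(C)OC(=O)[C@@H](C/C=C/COCc1ccccc1)OCC(=C)CC/C=C(\C)CC/C=C(\C)CCC=C(C)C | intermediate (not isolated)
14 | (2R,4E)-6-(benzyloxy)-2-{[(5E,9E)-6,10,14-trimethyl-2-methylidenepentadeca-5,9,13-trien-1-yl]oxy}hex-4-enoic acid | OC(=O)[C@@H](C/C=C/COCc1ccccc1)OCC(=C)CC/C=C(\C)CC/C=C(\C)CCC=C(C)C | intermediate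
15 | dilithium gem-diolate of 16 (3R,5E) | [Li]OC(C)(O[Li])[C@@H](C/C=C/COCc1ccccc1)OCC(=C)CC/C=C(\C)CC/C=C(\C)CCC=C(C)C | intermediate (not isolated)
16 | (3R,5E)-7-(benzyloxy)-3-{[(5E,9E)-6,10,14-trimethyl-2-methylidenepentadeca-5,9,13-trien-1-yl]oxy}hept-5-en-2-one | CC(=O)[C@@H](C/C=C/COCc1ccccc1)OCC(=C)CC/C=C(\C)CC/C=C(\C)CCC=C(C)C | intermediate
17 | 1-{(2R)-5-[(3E,7E)-4,8,12-trimethyltrideca-3,7,11-trien-1-yl]-3,6-dihydro-2H-pyran-2-yl}ethan-1-one | CC(=O)[C@H]1CC=C(CC/C=C(\C)CC/C=C(\C)CCC=C(C)C)CO1 | intermediate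
18 | potassium enolate of 17 (terminal, 2R) | [K]OC(=C)[C@H]1CC=C(CC/C=C(\C)CC/C=C(\C)CCC=C(C)C)CO1 | intermediate (not isolated)
19 | 1-{(2R)-5-[(3E,7E)-4,8,12-trimethyltrideca-3,7,11-trien-1-yl]-3,6-dihydro-2H-pyran-2-yl}ethenyl trifluoromethanesulfonate | C=C(OS(=O)(=O)C(F)(F)F)[C@H]1CC=C(CC/C=C(\C)CC/C=C(\C)CCC=C(C)C)CO1 | intermediate
20 | 2-{(2R)-5-[(3E,7E)-4,8,12-trimethyltrideca-3,7,11-trien-1-yl]-3,6-dihydro-2H-pyran-2-yl}prop-2-enoic acid | C=C(C(=O)O)[C@H]1CC=C(CC/C=C(\C)CC/C=C(\C)CCC=C(C)C)CO1 | target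

**Totals**
Total step count: 9. Longest linear sequence: 8 (steps 1, 2, 4, 5, 6, 7, 8, 9).

**Steps most likely to fail**

*Step 1.* The risks are O-alkylation, SN2′ attack on the farnesyl bromide and a modest yield. The fallback reverses the polarity of the coupling; it sets out from 2 and comes back at 4.
- Compound 2 is converted with sodium p-toluenesulfinate in DMF into (2E,6E)-farnesyl p-tolyl sulfone F1.
- The lithio anion of F1 (n-BuLi, THF, −78 °C) is alkylated with commercial methyl 2-(bromomethyl)acrylate. This gives methyl (5E,9E)-6,10,14-trimethyl-2-methylidene-4-tosylpentadeca-5,9,13-trienoate F2, which is racemic at the sulfone carbon.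
- DIBAL-H reduces the ester to the sulfonyl allylic alcohol F3.
- PdCl2(dppp)/LiBHEt3 removes the allylic sulfonyl group without moving or isomerising the E-alkene, which gives 4.

*Step 5.* The risks are a [2,3]-Wittig shift of the enolate through the second allyl ether and imperfect ketene acetal geometry, which would lower the enantiomeric ratio. The fallback postpones the etherification so that the rearranging enolate carries only one allyl unit; it sets out from 9, also uses 4, and comes back at 14.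
- Compound 9 is esterified (DCC, DMAP) with commercial [(4-methoxybenzyl)oxy]acetic acid to give (2S)-1-(benzyloxy)but-3-en-2-yl [(4-methoxybenzyl)oxy]acetate F4.
- The same Ireland–Claisen rearrangement gives (2R,4E)-6-(benzyloxy)-2-[(4-methoxybenzyl)oxy]hex-4-enoic acid F5.
- DDQ in wet CH2Cl2 releases (2R,4E)-6-(benzyloxy)-2-hydroxyhex-4-enoic acid F6.
- The disodium salt of F6 (NaH, THF/DMF) is O-alkylated with the methanesulfonate of 4, F7 (made with MsCl, Et3N), which gives 14.

*Step 8.* The risks are deprotonation at C2–H instead of CH3, which gives the regioisomeric triflate and racemisation. The fallback avoids a ketone enolate altogether; it sets out from 17 and comes back at 20, bypassing 19.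
- Compound 17 is condensed with 2,4,6-triisopropylbenzenesulfonohydrazide to give the (E)-trisylhydrazone F8.
- The hydrazone geometry directs n-BuLi (2.2 equiv, THF/TMEDA, −78 → −10 °C, Shapiro reaction) to the methyl side and gives the 2-lithioalkene F9.
- F9 is re-cooled at once to −78 °C, to prevent β-alkoxide loss, and carboxylated with CO2 to give 20.

**Further compounds**
F1 | step 1 | (2E,6E)-farnesyl p-tolyl sulfone | Cc1ccc(cc1)S(=O)(=O)C/C=C(\C)CC/C=C(\C)CCC=C(C)C
F2 | step 1 | methyl (5E,9E)-6,10,14-trimethyl-2-methylidene-4-(4-methylbenzenesulfonyl)pentadeca-5,9,13-trienoate (racemic at C4) | COC(=O)C(=C)CC(/C=C(\C)CC/C=C(\C)CCC=C(C)C)S(=O)(=O)c1ccc(C)cc1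
F3 | step 1 | (5E,9E)-6,10,14-trimethyl-2-methylidene-4-(4-methylbenzenesulfonyl)pentadeca-5,9,13-trien-1-ol (racemic at C4) | OCC(=C)CC(/C=C(\C)CC/C=C(\C)CCC=C(C)C)S(=O)(=O)c1ccc(C)cc1
F4 | step 5 | (2S)-1-(benzyloxy)but-3-en-2-yl [(4-methoxybenzyl)oxy]acetate | C=C[C@H](OC(=O)COCc1ccc(OC)cc1)COCc1ccccc1
F5 | step 5 | (2R,4E)-6-(benzyloxy)-2-[(4-methoxybenzyl)oxy]hex-4-enoic acid | OC(=O)[C@@H](C/C=C/COCc1ccccc1)OCc1ccc(OC)cc1
F6 | step 5 | (2R,4E)-6-(benzyloxy)-2-hydroxyhex-4-enoic acid | OC(=O)[C@@H](C/C=C/COCc1ccccc1)O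
F7 | step 5 | (5E,9E)-6,10,14-trimethyl-2-methylidenepentadeca-5,9,13-trien-1-yl methanesulfonate | CS(=O)(=O)OCC(=C)CC/C=C(\C)CC/C=C(\C)CCC=C(C)C
F8 | step 8 | (E)-2,4,6-triisopropylbenzenesulfonylhydrazone of 17 (2R) | C/C(=N\NS(=O)(=O)c1c(C(C)C)cc(C(C)C)cc1C(C)C)[C@H]1CC=C(CC/C=C(\C)CC/C=C(\C)CCC=C(C)C)CO1
F9 | step 8 | 1-{(2R)-5-[(3E,7E)-4,8,12-trimethyltrideca-3,7,11-trien-1-yl]-3,6-dihydro-2H-pyran-2-yl}ethenyllithium | [Li]C(=C)[C@H]1CC=C(CC/C=C(\C)CC/C=C(\C)CCC=C(C)C)CO1
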